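The percent of substrate charged is the unit of this ledger, and each percent must stand as substrate, open intermediate, target or over-reaction product. Substrate is the limiting reagent, its charge of 2.0 M being smaller than the 2.60 M of partner, with one partner taken up per target.

| flask | substrate | partner | remark | time |
|---|---|---|---|---|
| cedar | 1 M | 2.6 M (in portions, 4) | run made earlier; portions every 6.0 s |  |
| oak | 1.5 M | 2.6 M (in portions, 4) | run made earlier; portions every 6.0 s |  |
| flask | 2.0 M | 2.60 M (in portions, 4) | the portions of partner follow each other after 6.0 s, the first at the start | 15 min |

| run | time / min | target / % | open intermediate / % |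
|---|---|---|---|
| cedar | 1.50 | 1.9 | 45.9 |
| cedar | 3.00 | 13.3 | 46.1 |
| cedar | 5.00 | 31.7 | 38.9 |
| cedar | 6.00 | 37.5 | 34.4 |
| cedar | 8.00 | 49.4 | 29.1 |
| cedar | 10.0 | 59.1 | 22.2 |
| oak | 0.667 | 0 | 30.9 |
| oak | 1.33 | 3.3 | 44.9 |
| oak | 2.00 | 7.3 | 49.8 |
| oak | 3.00 | 13.6 | 47.4 |
| oak | 5.00 | 28.2 | 40.2 |
| oak | 10.0 | 56.7 | 22.7 |

(scatter of a reading: 1 percentage point)

- concentration of target at 15 min, in M
- concentration of open intermediate at 15 min, in M
- concentration of substrate at 15 min, in M
- concentration of partner at 15 min, in M

The runs read target and open intermediate, so the charge beyond target can be reckoned at each reading. Define the open share φ as open intermediate divided by substrate and open intermediate together; the runs give that sum as the charge less target, with any over-reaction product, which they do not read, counted in it. Dividing two amounts of one moment takes time out. In the cedar run, target climbs from 31.7 % at 5.00 min to 59.1 % at 10.0 min, while φ read there moves from 0.570 to 0.543. Each reading scatters by 1 percentage point. The cedar and oak readings at those two times average 0.549. The runs show no column for partner, so this ledger makes no entry for it.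

The forecast gives target 1.25 M, open intermediate 0.34 M, substrate 0.26 M and partner 0.15 M, with this ground for target: “Allowing for some over-reaction and partner loss gives about 1.25 M.” Its entries for target, open intermediate and substrate leave 0.150 M of the charge outside them. The ledger kept here differs. It takes the forecast's target, books nothing to over-reaction product and so has 0.750 M to divide, which φ splits into 0.412 M of open intermediate and 0.338 M of substrate.

The flask at 15 min gives target 1.31 M, open intermediate 0.392 M, substrate 0.272 M and partner 0.0668 M.

    partner ⇌ dormant form (K = 2.30, k = 0.00260 s⁻¹)
    partner → second intermediate (k = 0.00570 s⁻¹)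
    target → over-reaction product (k = 3.80 × 10⁻⁵ s⁻¹)
    open intermediate + second intermediate → target (k = 0.00240 M⁻¹ s⁻¹)
    substrate ⇌ open intermediate (K = 1.60, k = 0.0110 s⁻¹)

At 15 min the flask holds 0.0256 M of over-reaction product, against the 0.150 M the forecast's entries leave outside them. Its charge beyond target and over-reaction product is then 0.664 M, of which φ books 0.365 M as open intermediate, and the flask holds 0.392 M. The same flask read at 25 min holds target 1.57 M and over-reaction product 0.0589 M, which leaves 0.369 M. There φ books 0.203 M as open intermediate, and that flask holds 0.219 M.

All runs were computed with made-up constants, and the scatter is random.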